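The numbers in the tables come from a simulation for substances that don't exist, noise included.

**The decision.** Decide before charging whether north, north-west and north-east end on starting material, mono adduct or bis adduct, and how much bis adduct north holds. Count turnovers for this, with partner in equivalents of the starting material charged.

common to all: starting material 0.20 M
- birch: partner 0.085 M; run made earlier
- alder: partner 0.52 M; run made earlier
- north: partner 0.240 M; time 6.0 h
- north-west: partner 0.160 M; time 6.0 h
- north-east: partner 0.600 M; time 6.0 h

- birch (time / h: bis adduct / %, starting material / %): 0.167: 0, 95.9; 0.500: 2.8, 90.1; 0.833: 0, 82.9; 1.33: 0.2, 75.1; 2.00: 1.1, 67.0; 2.50: 2.6, 61.1; 3.00: 2.3, 55.8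
- alder (time / h: bis adduct / %, starting material / %): 0.250: 8.6, 70.9; 0.333: 10.0, 65.4; 0.500: 15.9, 50.1; 0.833: 24.4, 31.3; 1.33: 30.1, 16.1; 2.00: 29.8, 6.8; 3.00: 31.4, 2.3

(scatter of a reading: 1 percentage point)

* which of these holds the largest part of the starting material at the end of north (bis adduct / mono adduct / starting material)
* which of these holds the largest part of the starting material at the end of north-west (bis adduct / mono adduct / starting material)
* which of these holds the largest part of the starting material at the end of north-east (bis adduct / mono adduct / starting material)
* amount of bis adduct at the end of north, in percent of the starting material charged

- the earlier runs were read with a standard deviation of 1 percentage point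

**Main step.** Take first the step from starting material and partner to mono adduct. The decay looks pseudo-first-order: birch loses 0.194 h⁻¹ and alder 1.37 h⁻¹. Per equivalent of partner, that is a pace of 0.458 h⁻¹ in birch and 0.528 h⁻¹ in alder. I carry the birch pace, the lower, as the cautious figure for what survives. Pace times equivalents times hours is the turnover count, which for north is 3.29. Each turnover divides what is left by e, so I count north keeping 3.71 % of its starting material and losing the other 96.3 %.

**Second partner.** Now let mono adduct take a second partner to bis adduct. Alder's bis adduct is 29.6 % of the starting material consumed at the first reading and 32.1 % at the last. That shows no lag, so I treat mono adduct as a passing stage and drop it from the contest.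

**The rest.** Something unread takes the remainder, in competition with partner. The odds of bis adduct against that route, per equivalent, read 0.129 in birch and 0.182 in alder. For north these give 12.9 % and 17.3 % of bis adduct. I commit to the lower, read from birch, whose partner charge lies nearer to north's than alder's does. North-west counts 2.20, leaving 11.1 % of starting material against 8.32 % of bis adduct. North-east counts 8.24, leaving 0.0265 % against 27.9 %. My call is therefore bis adduct, starting material, bis adduct.

**The forecast.** The forecast named mono adduct, mono adduct and mono adduct, with 15 % of bis adduct in north (range 11 % to 20 %): “Mono adduct dominates everywhere”.

**The result.** Of the asked species, north ends on bis adduct, north-west on starting material and north-east on bis adduct, and north holds 11.1 % of bis adduct.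

    partner + mono adduct → bis adduct + by-product (k = 0.00190 M⁻¹ s⁻¹)
    starting material + partner → mono adduct + by-product (k = 7.10 × 10⁻⁴ M⁻¹ s⁻¹)
    starting material + by-product → side product A (k = 6.90 × 10⁻⁴ M⁻¹ s⁻¹)
    starting material + bis adduct → side product C (k = 8.80 × 10⁻⁴ M⁻¹ s⁻¹)
    mono adduct → side product B (k = 6.00 × 10⁻⁴ s⁻¹)

**The check.** North's count of 3.29 left 3.71 % of starting material, and north holds 3.22 %. North's bis adduct is held down in part by the loss of mono adduct to side product B, which weighs more than the shrinking supply of partner: without that step north gives 33.0 % instead of 11.1 %. A neighbour of north with 0.480 equiv of partner counts 1.32, which leaves 26.7 %. That neighbour holds 33.9 % of starting material, with 14.3 % of its partner charge left.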